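**Plan**
- Retrosynthetic cuts: the ten O-benzyl groups; then the interflavan C4–C8 bond (a C4 cation of the upper unit, released from a 4-phenylsulfanyl group, plus C8 of a benzylated catechin 3-O-ester); then ring C of the upper unit across O1–C8a and C3–C4 in a single anionic [3+3] annulation.
- Enabling feature: ring C of the upper unit carries oxygen on both C2 (ring O1) and C3 and is fused to a phloroglucinol ring A. The C2–C3 edge can therefore be a trans 2-benzyloxy-3-aryl oxirane (O1 latent as the epoxide oxygen, C3 an acetal-type electrophile). Ring A with C4 can be an ortho-fluorobenzyl phenyl sulfide (C4 acidified by sulfur, C8a an SNAr acceptor).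
- Forward order: ring A sulfide (from 1,3,5-trifluorobenzene) and ring B epoxy ether (from 3,4-bis(benzyloxy)benzaldehyde) are joined with closure of ring C; the product is united with the catechin ester; hydrogenolysis finishes.
- Stereochemistry: Shi epoxidation sets C2; inversion at C3 on epoxide opening relays this to the 2,3-cis pair; C4 is set in the coupling, anti to the C3 and C2 substituents (4β); C2 and C3 of the lower unit are bought with (+)-catechin.

Key step: step 8

Remark: C4 of compound 14 is expected as an epimer mixture and is left unassigned on purpose, because this centre becomes planar in step 11; the facial sense of the Shi epoxidation is assumed to follow that known for trans-β-methylstyrene.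

**Route**

Step 1
Reactants: 1 1,3,5-trifluorobenzene
Product: 3 1,3-bis(benzyloxy)-5-fluorobenzene, via 1-(benzyloxy)-3,5-difluorobenzene 2 (not isolated)
Conditions: BnOH (2.1 equiv), NaH (2.2 equiv), NMP, 0 → 100 °C
Reagents that add atoms: benzyl alcohol, OCc1ccccc1
Why: Twofold nucleophilic aromatic substitution of fluoride by benzyloxide should stop at the monofluoride, because each alkoxy group introduced slows the next displacement.

Step 2
Reactants: 3 1,3-bis(benzyloxy)-5-fluorobenzene
Product: 5 2,4-bis(benzyloxy)-6-fluorobenzaldehyde, via aryl iminium dichlorophosphate 4 (not isolated)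
Conditions: POCl3, DMF, 0 → 60 °C; then aq. NaOAc
Reagents that add atoms: N,N-dimethylformamide, CN(C)C=O; water, O
Why: Vilsmeier–Haack formylation should take place para to one benzyloxy group at the less hindered position next to fluorine, as is usual for 1-halo-3,5-dialkoxybenzenes.

Step 3
Reactants: 5 2,4-bis(benzyloxy)-6-fluorobenzaldehyde
Product: 6 [2,4-bis(benzyloxy)-6-fluorophenyl]methanol
Conditions: NaBH4, THF–MeOH, 0 °C
Reagents that add atoms: none
Why: Borohydride reduction of an aryl aldehyde leaves aryl fluoride and benzyl ethers untouched.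

Step 4
Reactants: 6 [2,4-bis(benzyloxy)-6-fluorophenyl]methanol
Product: 7 1,5-bis(benzyloxy)-3-fluoro-2-[(phenylsulfanyl)methyl]benzene (ring A sulfide)
Conditions: PhSSPh, PBu3, pyridine, rt
Reagents that add atoms: diphenyl disulfide, c1ccccc1SSc1ccccc1
Why: The phosphine–disulfide redox condensation (Hata reaction) should convert the electron-rich benzylic alcohol into the sulfide through an alkoxyphosphonium ion displaced by thiolate.

Step 5
Reactants: 8 3,4-bis(benzyloxy)benzaldehyde
Product: 9 1,2-bis(benzyloxy)-4-[(E)-2-iodoethenyl]benzene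
Conditions: CHI3, CrCl2, THF, 0 °C, dark
Reagents that add atoms: iodoform, IC(I)I
Why: Takai olefination of an aryl aldehyde with the geminal dichromium reagent should give the (E)-vinyl iodide.

Step 6
Reactants: 9 1,2-bis(benzyloxy)-4-[(E)-2-iodoethenyl]benzene
Product: 10 1,2-bis(benzyloxy)-4-[(E)-2-(benzyloxy)ethenyl]benzene
Conditions: BnOH, CuI (10 mol %), 3,4,7,8-tetramethyl-1,10-phenanthroline (20 mol %), Cs2CO3, toluene, 80 °C
Reagents that add atoms: benzyl alcohol, OCc1ccccc1
Why: Ullmann-type copper-catalysed C–O coupling of a vinyl iodide with an alcohol should proceed with retention of the alkene geometry.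

Step 7
Reactants: 10 1,2-bis(benzyloxy)-4-[(E)-2-(benzyloxy)ethenyl]benzene
Product: 11 (2S,3R)-2-(benzyloxy)-3-[3,4-bis(benzyloxy)phenyl]oxirane (trans; aryl-bearing carbon R)
Conditions: D-fructose-derived Shi ketone (30 mol %), Oxone (2KHSO5·KHSO4·K2SO4), K2CO3, Bu4NHSO4, MeCN–dimethoxymethane–aq. Na2B4O7 buffer (pH 10.5), −10 °C; cold extraction into Et3N-doped pentane–Et2O, used crude
Reagents that add atoms: potassium peroxymonosulfate, [K+].[O-]S(=O)(=O)OO
Why: Shi asymmetric epoxidation of the electron-rich trans alkene through the spiro dioxirane transition state should give the trans epoxy ether with the aryl-bearing carbon R, and the basic medium protects the acid-labile product.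

Step 8
Reactants: 7 1,5-bis(benzyloxy)-3-fluoro-2-[(phenylsulfanyl)methyl]benzene; 11 (2S,3R)-2-(benzyloxy)-3-[3,4-bis(benzyloxy)phenyl]oxirane
Product: 14 (2R,3S,4RS)-3,5,7-tris(benzyloxy)-2-[3,4-bis(benzyloxy)phenyl]-4-(phenylsulfanyl)chromane (penta-O-benzyl-4-phenylsulfanyl-epicatechin as C4 epimers), via lithiated sulfide 12 (not isolated), via ring-opened lithium alkoxide 13 (not isolated)
Conditions: 7, LDA (LiN(i-Pr)2, 1.05 equiv), THF, −78 °C; 11, −78 → −30 °C; then DMPU, −30 → 50 °C
Reagents that add atoms: none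
Why: Proposed new method: the α-sulfanyl benzyllithium 12 should attack the alkoxy-bearing (acetal-type) carbon of the trans epoxy ether in an SN2 manner to form C3–C4, and the benzylic lithium alkoxide 13 thus unmasked at O1 should displace the ortho fluoride on warming to form O1–C8a, an anionic [3+3] annulation overall. The closest known reaction types are the opening of 1,2-anhydro sugars (glycal epoxides) at the anomeric carbon by carbon nucleophiles and the alkoxide SNAr pyran closure onto 3,5-dialkoxyfluorobenzenes. The only ring closed is the pyran ring C, by 6-exo-trig addition–elimination at C8a through a Meisenheimer intermediate with loss of LiF. C2 keeps the configuration set in step 7, C3 is set by inversion of the trans epoxide, which translates into the 2,3-cis relation, and C4 is left uncontrolled because it is planarised in step 11. The step needs benzylic rather than ring deprotonation (secured by the reversible amide base at −78 °C, which selects the more acidic α-sulfanyl benzylic C–H), attack at C3 rather than at the benzylic C2 and without ionisation (secured by the alkoxy activation of C3 and the absence of any Lewis acid). Cyclisation through O1 only is secured because O3 is a benzyl ether from the outset.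

Step 9
Reactants: 15 (+)-catechin
Product: 16 5,7,3',4'-tetra-O-benzyl-(+)-catechin
Conditions: BnBr (4.2 equiv), K2CO3, DMF, 0 °C → rt
Reagents that add atoms: benzyl bromide, BrCc1ccccc1
Why: Williamson etherification with carbonate base should benzylate the four phenols and leave the far less acidic secondary alcohol free.

Step 10
Reactants: 16 5,7,3',4'-tetra-O-benzyl-(+)-catechin; 17 4-(benzyloxy)benzoyl chloride
Product: 18 5,7,3',4'-tetra-O-benzyl-(+)-catechin 3-O-[4-(benzyloxy)benzoate]
Conditions: Et3N, DMAP (cat.), CH2Cl2, 0 °C → rt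
Reagents that add atoms: none
Why: DMAP-catalysed acylation of the single free hydroxyl by the acid chloride touches no stereocentre.

Step 11
Reactants: 14 penta-O-benzyl-4-phenylsulfanyl-epicatechin (C4 epimers); 18 5,7,3',4'-tetra-O-benzyl-(+)-catechin 3-O-[4-(benzyloxy)benzoate] (3 equiv)
Product: 19 protected dimer
Conditions: AgBF4 (1.2 equiv), 4 Å MS, CH2Cl2–THF, −40 → 0 °C
Reagents that add atoms: none
Why: Thiophilic ionisation of the C4–S bond should give the dialkoxy-stabilised flavan-4-yl cation from either C4 epimer, and Friedel–Crafts alkylation by C8 of 18 from the face anti to the C3 benzyloxy and C2 aryl groups should set C4 as 4β (3,4-trans).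

Step 12
Reactants: 19 protected dimer
Product: 20 target
Conditions: H2 (1 atm), Pd(OH)2/C, THF–MeOH–H2O, rt
Reagents that add atoms: none
Why: Catalytic hydrogenolysis should cleave all ten benzyl ethers while the aryl ester, the interflavan C–C bond and the five stereocentres stay untouched.

**Compound list**
1 | 1,3,5-trifluorobenzene | Fc1cc(F)cc(F)c1 | starting material
2 | 1-(benzyloxy)-3,5-difluorobenzene | Fc1cc(F)cc(OCc2ccccc2)c1 | intermediate (not isolated)
3 | 1,3-bis(benzyloxy)-5-fluorobenzene | Fc1cc(OCc2ccccc2)cc(OCc2ccccc2)c1 | intermediate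
4 | N-[2,4-bis(benzyloxy)-6-fluorobenzylidene]-N-methylmethanaminium dichlorophosphate | C[N+](C)=Cc1c(F)cc(OCc2ccccc2)cc1OCc1ccccc1.[O-]P(=O)(Cl)Cl | intermediate (not isolated)
5 | 2,4-bis(benzyloxy)-6-fluorobenzaldehyde | O=Cc1c(F)cc(OCc2ccccc2)cc1OCc1ccccc1 | intermediate
6 | [2,4-bis(benzyloxy)-6-fluorophenyl]methanol | OCc1c(F)cc(OCc2ccccc2)cc1OCc1ccccc1 | intermediate
7 | 1,5-bis(benzyloxy)-3-fluoro-2-[(phenylsulfanyl)methyl]benzene | Fc1cc(OCc2ccccc2)cc(OCc2ccccc2)c1CSc1ccccc1 | intermediate
8 | 3,4-bis(benzyloxy)benzaldehyde | O=Cc1ccc(OCc2ccccc2)c(OCc2ccccc2)c1 | starting material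
9 | 1,2-bis(benzyloxy)-4-[(E)-2-iodoethenyl]benzene | I/C=C/c1ccc(OCc2ccccc2)c(OCc2ccccc2)c1 | intermediate
10 | 1,2-bis(benzyloxy)-4-[(E)-2-(benzyloxy)ethenyl]benzene | O(Cc1ccccc1)/C=C/c1ccc(OCc2ccccc2)c(OCc2ccccc2)c1 | intermediate
11 | (2S,3R)-2-(benzyloxy)-3-[3,4-bis(benzyloxy)phenyl]oxirane (trans) | O1[C@H](c2ccc(OCc3ccccc3)c(OCc3ccccc3)c2)[C@H]1OCc1ccccc1 | intermediate
12 | [2,4-bis(benzyloxy)-6-fluorophenyl](phenylsulfanyl)methyllithium | [Li]C(Sc1ccccc1)c1c(F)cc(OCc2ccccc2)cc1OCc1ccccc1 | intermediate (not isolated)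
13 | lithium (1R,2S)-2-(benzyloxy)-1-[3,4-bis(benzyloxy)phenyl]-3-[2,4-bis(benzyloxy)-6-fluorophenyl]-3-(phenylsulfanyl)propan-1-olate (chain C3 unassigned) | [Li]O[C@H](c1ccc(OCc2ccccc2)c(OCc2ccccc2)c1)[C@@H](C(Sc1ccccc1)c1c(F)cc(OCc2ccccc2)cc1OCc1ccccc1)OCc1ccccc1 | intermediate (not isolated)
14 | (2R,3S,4RS)-3,5,7-tris(benzyloxy)-2-[3,4-bis(benzyloxy)phenyl]-4-(phenylsulfanyl)chromane | C1(Sc2ccccc2)c2c(OCc3ccccc3)cc(OCc3ccccc3)cc2O[C@H](c2ccc(OCc3ccccc3)c(OCc3ccccc3)c2)[C@@H]1OCc1ccccc1 | intermediate
15 | (+)-catechin, (2R,3S) | O[C@H]1Cc2c(O)cc(O)cc2O[C@@H]1c1ccc(O)c(O)c1 | starting material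
16 | 5,7,3',4'-tetra-O-benzyl-(+)-catechin | O[C@H]1Cc2c(OCc3ccccc3)cc(OCc3ccccc3)cc2O[C@@H]1c1ccc(OCc2ccccc2)c(OCc2ccccc2)c1 | intermediate
17 | 4-(benzyloxy)benzoyl chloride | O=C(Cl)c1ccc(OCc2ccccc2)cc1 | starting material
18 | 5,7,3',4'-tetra-O-benzyl-(+)-catechin 3-O-[4-(benzyloxy)benzoate] | O=C(O[C@H]1Cc2c(OCc3ccccc3)cc(OCc3ccccc3)cc2O[C@@H]1c1ccc(OCc2ccccc2)c(OCc2ccccc2)c1)c1ccc(OCc2ccccc2)cc1 | intermediate
19 | protected dimer | O=C(O[C@H]1Cc2c(OCc3ccccc3)cc(OCc3ccccc3)c([C@H]3c4c(OCc5ccccc5)cc(OCc5ccccc5)cc4O[C@H](c4ccc(OCc5ccccc5)c(OCc5ccccc5)c4)[C@@H]3OCc3ccccc3)c2O[C@@H]1c1ccc(OCc2ccccc2)c(OCc2ccccc2)c1)c1ccc(OCc2ccccc2)cc1 | intermediate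
20 | target; upper unit 2R,3R,4R, lower unit 2R,3S | O=C(O[C@H]1Cc2c(O)cc(O)c([C@H]3c4c(O)cc(O)cc4O[C@H](c4ccc(O)c(O)c4)[C@@H]3O)c2O[C@@H]1c1ccc(O)c(O)c1)c1ccc(O)cc1 | target

**Count**
Total steps: 12. Longest linear sequence: 7 steps (1, 2, 3, 4, 8, 11, 12).

**Steps most likely to fail**

Step 8 (Proposed new method). The lithiated sulfide may attack the benzylic epoxide carbon instead of the alkoxy-bearing one, the epoxy ether may ionise so that inversion at C3 is lost, or ring metalation next to fluorine may compete with benzylic deprotonation. The fallback uses only known chemistry, sets out from compound 16 and comes back at compound 20. Compound 16 is oxidised with Dess–Martin periodinane to (2R)-5,7-bis(benzyloxy)-2-[3,4-bis(benzyloxy)phenyl]chroman-3-one F1. Reduction with L-Selectride (LiBH(s-Bu)3) from the face opposite the C2 aryl group should give 5,7,3',4'-tetra-O-benzyl-(−)-epicatechin F2. Benzylic oxidation at C4 with DDQ in the presence of 2-ethoxyethanol should give 4β-(2-ethoxyethoxy)-5,7,3',4'-tetra-O-benzyl-epicatechin F3. TMSOTf-catalysed condensation of F3 with an excess of 18 at −78 °C should give the nona-O-benzyl dimer with a free upper 3-hydroxyl F4, and hydrogenolysis under the conditions of step 12 should give 20.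

Step 7. The acid-labile epoxy ether may hydrolyse or rearrange in the aqueous medium, or the facial discrimination of an alkoxy-substituted alkene may be poor. The fallback sets out from compound 10 and comes back at compound 19; it relays absolute configuration from the catechin unit instead of from a catalyst. Anhydrous dimethyldioxirane in acetone at −40 °C should give the racemic trans epoxy ether, that is 11 together with its enantiomer (2R,3S)-2-(benzyloxy)-3-[3,4-bis(benzyloxy)phenyl]oxirane F5. Under the conditions of step 8 the racemate should give 14 together with its enantiomer (2S,3R,4RS)-3,5,7-tris(benzyloxy)-2-[3,4-bis(benzyloxy)phenyl]-4-(phenylsulfanyl)chromane F7, the latter through the enantiomeric lithium alkoxide F6. Coupling with enantiopure 18 under the conditions of step 11 should give 19 and the diastereomer with an ent-epicatechin upper unit F8, which are separable by chromatography.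

Step 11. The flavan-4-yl cation may be captured by ring A of a second molecule of 14 (oligomerisation) faster than by the hindered, 3-O-acylated nucleophile, or attack may occur through C6 of 18. The fallback sets out from compounds 14 and 16 and comes back at compound 19; it changes the order of bond formation. Compound 14 is coupled under the same silver activation with an excess of the free alcohol 16, the less hindered nucleophile, to give the nona-O-benzyl (4β→8) dimer F9. Its only free hydroxyl is then acylated with 17 (Et3N, DMAP) to give 19.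

**Further compounds**
F1 | step 8 | (2R)-5,7-bis(benzyloxy)-2-[3,4-bis(benzyloxy)phenyl]chroman-3-one | O=C1Cc2c(OCc3ccccc3)cc(OCc3ccccc3)cc2O[C@@H]1c1ccc(OCc2ccccc2)c(OCc2ccccc2)c1
F2 | step 8 | 5,7,3',4'-tetra-O-benzyl-(−)-epicatechin | O[C@@H]1Cc2c(OCc3ccccc3)cc(OCc3ccccc3)cc2O[C@@H]1c1ccc(OCc2ccccc2)c(OCc2ccccc2)c1
F3 | step 8 | 4β-(2-ethoxyethoxy)-5,7,3',4'-tetra-O-benzyl-epicatechin | CCOCCO[C@H]1c2c(OCc3ccccc3)cc(OCc3ccccc3)cc2O[C@H](c2ccc(OCc3ccccc3)c(OCc3ccccc3)c2)[C@@H]1O
F4 | step 8 | nona-O-benzyl derivative of the target with a free upper 3-hydroxyl | O=C(O[C@H]1Cc2c(OCc3ccccc3)cc(OCc3ccccc3)c([C@H]3c4c(OCc5ccccc5)cc(OCc5ccccc5)cc4O[C@H](c4ccc(OCc5ccccc5)c(OCc5ccccc5)c4)[C@@H]3O)c2O[C@@H]1c1ccc(OCc2ccccc2)c(OCc2ccccc2)c1)c1ccc(OCc2ccccc2)cc1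
F5 | step 7 | (2R,3S)-2-(benzyloxy)-3-[3,4-bis(benzyloxy)phenyl]oxirane | O1[C@@H](c2ccc(OCc3ccccc3)c(OCc3ccccc3)c2)[C@@H]1OCc1ccccc1
F6 | step 7 | lithium (1S,2R)-2-(benzyloxy)-1-[3,4-bis(benzyloxy)phenyl]-3-[2,4-bis(benzyloxy)-6-fluorophenyl]-3-(phenylsulfanyl)propan-1-olate | [Li]O[C@@H](c1ccc(OCc2ccccc2)c(OCc2ccccc2)c1)[C@H](C(Sc1ccccc1)c1c(F)cc(OCc2ccccc2)cc1OCc1ccccc1)OCc1ccccc1
F7 | step 7 | (2S,3R,4RS)-3,5,7-tris(benzyloxy)-2-[3,4-bis(benzyloxy)phenyl]-4-(phenylsulfanyl)chromane | C1(Sc2ccccc2)c2c(OCc3ccccc3)cc(OCc3ccccc3)cc2O[C@@H](c2ccc(OCc3ccccc3)c(OCc3ccccc3)c2)[C@H]1OCc1ccccc1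
F8 | step 7 | (4α→8) diastereomer of 19 with an ent-epicatechin upper unit | O=C(O[C@H]1Cc2c(OCc3ccccc3)cc(OCc3ccccc3)c([C@@H]3c4c(OCc5ccccc5)cc(OCc5ccccc5)cc4O[C@@H](c4ccc(OCc5ccccc5)c(OCc5ccccc5)c4)[C@H]3OCc3ccccc3)c2O[C@@H]1c1ccc(OCc2ccccc2)c(OCc2ccccc2)c1)c1ccc(OCc2ccccc2)cc1
F9 | step 11 | nona-O-benzyl (4β→8) dimer with a free lower 3-hydroxyl | O[C@H]1Cc2c(OCc3ccccc3)cc(OCc3ccccc3)c([C@H]3c4c(OCc5ccccc5)cc(OCc5ccccc5)cc4O[C@H](c4ccc(OCc5ccccc5)c(OCc5ccccc5)c4)[C@@H]3OCc3ccccc3)c2O[C@@H]1c1ccc(OCc2ccccc2)c(OCc2ccccc2)c1
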